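The earlier runs and the new flask are simulated from invented constants, noise included.

Read both flasks at 25 min, and hold that time against one other: how long target lasts beside reagent.

| flask | solid substrate | reagent | initiator | temperature | remark | time |
|---|---|---|---|---|---|---|
| south-west | 0.50 M | 1.5 equiv (fed, over 10 min) | 2.5 mol% | 25 °C | run made earlier; the fed solution adds 0.50 times the starting volume |  |
| north-west | 0.79 M | 1.5 equiv (fed, over 10 min) | 2.5 mol% | 50 °C | run made earlier; the fed solution adds 0.50 times the starting volume |  |
| Saturday's | 0.36 M | 1.50 equiv | 2.5 mol% | 30 °C | everything together at the start, the whole solution of reagent included, so that from the start the volume is larger by 0.50 times the starting volume | 25 min |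
| Monday's | 0.36 M | 1.50 equiv (fed, over 10 min) | 2.5 mol% | 70 °C | the fed solution adds 0.50 times the starting volume | 25 min |

| run | time / min | target / % | over-reaction product / % |
|---|---|---|---|
| south-west | 8.00 | 2.2 | 0 |
| south-west | 25.0 | 8.5 | 0 |
| south-west | 40.0 | 12.7 | 1.6 |
| south-west | 60.0 | 18.3 | 2.6 |
| south-west | 90.0 | 23.0 | 5.5 |
| south-west | 120 | 27.2 | 9.6 |
| south-west | 150 | 28.5 | 12.6 |
| north-west | 4.00 | 3.9 | 0 |
| north-west | 5.00 | 4.6 | 0 |
| north-west | 8.00 | 9.6 | 1.2 |
| north-west | 10.0 | 11.7 | 3.4 |
| north-west | 15.0 | 15.1 | 6.8 |
| north-west | 25.0 | 20.4 | 13.7 |
| north-west | 40.0 | 22.4 | 23.6 |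

(standard deviation of a reading: 0.5 percentage points)

- which of the two ends with the higher share of target in all that became target or over-reaction product or isomer of the product ("neither" if they lie within 2 percentage points) (Saturday's / Monday's / neither)
- share of target in all that became target or over-reaction product or isomer of the product, Saturday's
- share of target in all that became target or over-reaction product or isomer of the product, Monday's

- charges are per starting volume, the dose included; the dosed solution carries all of it
- given per volume of solution although it is solid: solid substrate
- at the start none of the solid substrate is in solution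
- what has only dissolved of solid substrate counts as not reacted

Take the late stretch of each earlier run. Divide the gain in over-reaction product by the mean target and the minutes between; that is the frequency of target's loss to over-reaction product. Treat this loss as pseudo-first-order, with a frequency proportional to c(reagent). Reckon the reagent left at one per target and two per over-reaction product.

South-west, 60.0 min to 150 min: frequency 0.00475 min⁻¹, c(reagent) 0.371 M

North-west, 15.0 min to 40.0 min: frequency 0.0358 min⁻¹, c(reagent) 0.531 M

Per unit of c(reagent), the north-west reading is 5.28 times the south-west one. Spread that factor evenly over the degrees, and take c(reagent) as the charge in the final volume, 0.360 M.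

Saturday's, 30 °C: 108 min

Monday's, 70 °C: 7.54 min

Call these the over-reaction half-life: the time in which target halves by over-reaction at that c(reagent). Saturday's is longer than the time, Monday's shorter. Take target as climbing straight where the half-life is long; over-reaction product over target is then the time over the half-life, times ln(2)/2.

Saturday's: 0.0803, so a share of 92.6%, isomer of the product left uncounted

That straight line doesn't serve for Monday's, whose half-life is shorter than the time, so commit to Saturday's as the higher and give Monday's no figure. The readings carry no column for isomer of the product.

The forecast said Saturday's, with 92% for Saturday's and 50% for Monday's, and of the isomer “It may appear when hot, which would lower Monday's share”.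

The flask gives Saturday's: 87.0% against 7.62%.

    initiator → 2 initiating radical (k = 0.168 min⁻¹, Ea = 101 kJ mol⁻¹)
    starting material + initiating radical → chain carrier (k = 3.56 × 10⁵ M⁻¹ min⁻¹, Ea = 32.0 kJ mol⁻¹)
    reagent + chain carrier → target + initiating radical (k = 4.50 × 10⁵ M⁻¹ min⁻¹, Ea = 19.0 kJ mol⁻¹)
    2 chain carrier → ended chains (k = 6.60 × 10⁸ M⁻¹ s⁻¹, Ea = 12.0 kJ mol⁻¹)
    reagent + target → over-reaction product (k = 0.304 M⁻¹ min⁻¹, Ea = 60.0 kJ mol⁻¹)
    solid substrate ⇌ starting material, rate k6*(cs6 - [starting material]) while solid is left; crystals form when [starting material] > cs6 (solubility = 0.120 M, k = 0.0925 min⁻¹)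
    target ⇌ isomer of the product (K = 31.1, k = 0.258 min⁻¹, Ea = 86.0 kJ mol⁻¹, ΔH = −10.0 kJ mol⁻¹)
    (constants at 70 °C)

At 25.0 min Monday's holds 39.0% isomer of the product beside 4.18% target, and the forward half-life of target to isomer there, 2.7 min, is shorter than the time. Saturday's over-reaction product over target stands at 0.0851, against the reckoned 0.0803. Now take one more flask like Saturday's, with 6.00 equiv of reagent: scaling c(reagent) brings the over-reaction half-life to 27.0 min, close to the time, so the straight-line ratio of 0.321 is stretched there. Over-reaction product over target in that flask stands at 0.362.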